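**Strategy.** The furanone ring (O–C3=C2–C1(=O)–C10) is treated as the closed form of a ten-membered C1-oxo C2≡C3 ynone, so the carbocycle is disconnected at C1–C2. In one operation a chromium acetylide, generated from a C2 iodoalkyne, adds to the neopentyl C1 aldehyde, forming C1–C2 and the ten-membered ring; the cis C4=C5 alkene holds the termini together and the reagent spares lactone, esters and methylene lactone. The precursor is an open-chain C1 aldehyde bearing the trans α-methylene lactone (C6/C7), the C8 isovalerate, C9 acetate, a C10 silyl ether and the (Z)-iodoenyne, assembled by indium coupling at C7–C8 of a butenolide bromide with a lactate-derived aldehyde.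

Key step: step 21

Atom numbers follow the target: C1 ketone, C2=C3, C4(Me)=C5, C6 (lactone O), C7, C8 (isovalerate), C9 (acetate), C10 (Me, furanone O), C11=C13, C12 lactone carbonyl.

Assumption: (S,S)-ProPhenol is taken to give the 6R carbinol in step 9; if the sense of induction is the reverse, the antipodal ligand is used.

Remark: a chair transition state in the indium coupling of this cyclic allyl unit places O8 anti to C6 (8R, the wrong epimer), so C8 is reset by oxidation and C10-hydroxyl-directed reduction (steps 14 and 15).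

Step 1
Reactants: 1 (S)-lactic acid; 2 pivalaldehyde
Product: 3 (2S,5S)-2-tert-butyl-5-methyl-1,3-dioxolan-4-one
Conditions: p-TsOH (cat.), pentane, reflux, Dean–Stark trap; crystallisation at −78 °C
Reagents that add atoms: none
Why: Acid-catalysed acetalisation under equilibrium control favours the cis-2,5-disubstituted dioxolanone (self-regeneration-of-stereocentres template) and crystallisation removes the trans isomer; the lactate centre is untouched and the acetal centre (2S) is set thermodynamically.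

Step 2
Reactants: 3 (2S,5S)-2-tert-butyl-5-methyl-1,3-dioxolan-4-one; 4 acrolein
Product: 6 (2S,5R)-2-tert-butyl-5-[(1R)-1-hydroxyprop-2-en-1-yl]-5-methyl-1,3-dioxolan-4-one, via lithium enolate 5 (not isolated)
Conditions: LDA, THF, −78 °C; then 4, −78 °C; aq. NH4Cl
Reagents that add atoms: none
Why: Aldol addition of the dioxolanone enolate, in which the aldehyde enters anti to the tert-butyl group so that C10 is rebuilt with retention of the lactate configuration, while a Zimmerman–Traxler chair with vinyl equatorial (enolate methyl cis to O–Li) should favour the 9R carbinol; the minor C9 epimer is removed by chromatography.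

Step 3
Reactants: 6 (2S,5R)-2-tert-butyl-5-[(1R)-1-hydroxyprop-2-en-1-yl]-5-methyl-1,3-dioxolan-4-one
Product: 7 (2S,3R)-2-methylpent-4-ene-1,2,3-triol
Conditions: LiAlH4, THF, 0 °C → rt; Fieser work-up
Reagents that add atoms: none
Why: Hydride reduction of the acyl-acetal carbonyl releases C1 as a primary alcohol and unmasks the tertiary C10 hydroxyl (the acetal carbon leaves as neopentyl alcohol); no stereocentre is touched and the isolated vinyl group is inert.

Step 4
Reactants: 7 (2S,3R)-2-methylpent-4-ene-1,2,3-triol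
Product: 8 (2S,3R)-1-[(tert-butyldimethylsilyl)oxy]-2-methylpent-4-ene-2,3-diol
Conditions: TBSCl (1.05 equiv), imidazole, DCM, 0 °C
Reagents that add atoms: tert-butyldimethylsilyl chloride, CC(C)(C)[Si](C)(C)Cl
Why: Sterically controlled silylation, in which the primary C1 hydroxyl reacts far faster than the secondary allylic and the tertiary hydroxyls.

Step 5
Reactants: 8 (2S,3R)-1-[(tert-butyldimethylsilyl)oxy]-2-methylpent-4-ene-2,3-diol
Product: 9 (3R,4S)-5-[(tert-butyldimethylsilyl)oxy]-4-hydroxy-4-methylpent-1-en-3-yl acetate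
Conditions: Ac2O, pyridine, DMAP (cat.), DCM, 0 °C
Reagents that add atoms: acetic anhydride, CC(=O)OC(C)=O
Why: DMAP-catalysed acetylation takes the secondary C9 hydroxyl and leaves the tertiary C10 hydroxyl, which is kept free as the directing group for step 15.

Step 6
Reactants: 9 (3R,4S)-5-[(tert-butyldimethylsilyl)oxy]-4-hydroxy-4-methylpent-1-en-3-yl acetate
Product: 11 (2S,3S)-4-[(tert-butyldimethylsilyl)oxy]-3-hydroxy-3-methyl-1-oxobutan-2-yl acetate, via ozonide 10 (not isolated)
Conditions: O3, DCM, −78 °C; then PPh3, −78 °C → rt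
Reagents that add atoms: ozone, [O-][O+]=O
Why: Ozonolysis with reductive work-up cleaves the only C=C bond to reveal the C8 aldehyde without touching C9; the α-acetoxy aldehyde is used at once.

Step 7
Reactants: 12 (Z)-3-methylpent-2-en-4-yn-1-ol
Product: 14 (Z)-3-methyl-5-(trimethylsilyl)pent-2-en-4-yn-1-ol, via bis-silyl ether 13 (not isolated)
Conditions: n-BuLi (2.1 equiv), THF, −78 °C; TMSCl (2.3 equiv), −78 °C → rt; then 1 M aq. HCl
Reagents that add atoms: chlorotrimethylsilane, C[Si](C)(C)Cl
Why: Double deprotonation and bis-silylation followed by selective acid hydrolysis of the labile O–Si bond caps the alkyne, which would otherwise be zincated in step 9 and hydrogenated in step 10.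

Step 8
Reactants: 14 (Z)-3-methyl-5-(trimethylsilyl)pent-2-en-4-yn-1-ol
Product: 15 (Z)-3-methyl-5-(trimethylsilyl)pent-2-en-4-ynal
Conditions: MnO2 (activated, excess), DCM, rt
Reagents that add atoms: none
Why: Heterogeneous allylic oxidation under neutral conditions gives the enal with the Z geometry retained; the aldehyde is used without storage.

Step 9
Reactants: 15 (Z)-3-methyl-5-(trimethylsilyl)pent-2-en-4-ynal; 16 methyl propiolate
Product: 18 methyl (4R,5Z)-4-hydroxy-6-methyl-8-(trimethylsilyl)oct-5-ene-2,7-diynoate, via zinc acetylide 17 (not isolated)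
Conditions: Me2Zn, (S,S)-ProPhenol (20 mol %), Ph3P=O (40 mol %), toluene, 0 °C; 16 first, then 15
Reagents that add atoms: none
Why: Zinc–ProPhenol-catalysed enantioselective alkynylation of an α,β-unsaturated aldehyde, in which the chiral dinuclear zinc complex selects the aldehyde face and so sets C6 (R).

Step 10
Reactants: 18 methyl (4R,5Z)-4-hydroxy-6-methyl-8-(trimethylsilyl)oct-5-ene-2,7-diynoate
Product: 20 (5S)-5-[(1Z)-2-methyl-4-(trimethylsilyl)but-1-en-3-yn-1-yl]furan-2(5H)-one, via Z-hydroxy enoate 19 (not isolated)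
Conditions: H2 (1 atm), Pd/CaCO3 poisoned with Pb(OAc)2, quinoline, EtOAc, rt; then CSA (cat.), DCM, rt
Reagents that add atoms: none
Why: cis-Semihydrogenation (Lindlar type) of the electron-poor ynoate, which is reduced much faster than the silyl-capped alkyne, gives the Z-γ-hydroxy enoate that lactonises to the butenolide; C6 is not involved (the descriptor changes by priority only).

Step 11
Reactants: 20 (5S)-5-[(1Z)-2-methyl-4-(trimethylsilyl)but-1-en-3-yn-1-yl]furan-2(5H)-one; 21 formaldehyde (37 % aqueous)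
Product: 22 (5R)-3-(hydroxymethyl)-5-[(1Z)-2-methyl-4-(trimethylsilyl)but-1-en-3-yn-1-yl]furan-2(5H)-one
Conditions: PBu3 (20 mol %), THF/H2O, rt
Reagents that add atoms: none
Why: Morita–Baylis–Hillman α-hydroxymethylation (phosphine conjugate addition, aldol with formaldehyde, β-elimination) installs C13; the weakly basic phosphine limits γ-deprotonation at C6.

Step 12
Reactants: 22 (5R)-3-(hydroxymethyl)-5-[(1Z)-2-methyl-4-(trimethylsilyl)but-1-en-3-yn-1-yl]furan-2(5H)-one
Product: 23 (5R)-3-(bromomethyl)-5-[(1Z)-2-methyl-4-(trimethylsilyl)but-1-en-3-yn-1-yl]furan-2(5H)-one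
Conditions: PBr3, Et2O, 0 °C
Reagents that add atoms: phosphorus tribromide, BrP(Br)Br
Why: Standard conversion of a primary allylic alcohol into the allylic bromide without affecting the lactone or the silylalkyne.

Step 13
Reactants: 23 (5R)-3-(bromomethyl)butenolide; 11 C8 aldehyde
Product: 25 C7–C8 coupled α-methylene lactone with 8-OH (both epimers) 9-OAc 10-OH and 1-OTBS (full name in the list), via allylindium bromide 24 (not isolated)
Conditions: In powder (1.5 equiv), THF/H2O (1:1), rt
Reagents that add atoms: none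
Why: Indium-mediated Barbier allylation in which the allylindium reacts through its γ-carbon (C7) on the butenolide face anti to the C6 side chain, fixing 7R (6,7-trans) and unveiling the methylene lactone; C8 forms mainly as the 8R carbinol (chair transition state) and is erased in step 14.

Step 14
Reactants: 25 Barbier adduct (C8 epimers)
Product: 26 C8 ketone (full name in the list)
Conditions: Dess–Martin periodinane, NaHCO3, DCM, 0 °C → rt
Reagents that add atoms: none
Why: Dess–Martin oxidation of the secondary carbinol under buffered, base-free conditions converges both C8 epimers to one β-hydroxy ketone while avoiding enolisation towards C7 or C9.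

Step 15
Reactants: 26 C8 ketone
Product: 27 (8S)-alcohol (full name in the list)
Conditions: Me4NBH(OAc)3, MeCN/AcOH (1:1), −30 °C
Reagents that add atoms: none
Why: Evans–Saksena reduction, in which the free tertiary C10 hydroxyl binds boron and delivers hydride intramolecularly through a chair with C7 and the C9 acetate equatorial, giving the 1,3-anti diol (8S); the enoate, lactone and alkyne are not reduced by this reagent.

Step 16
Reactants: 27 (8S)-alcohol
Product: 28 C8 isovalerate (full name in the list)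
Conditions: 3-methylbutanoic anhydride, DMAP (cat.), pyridine, DCM, 0 °C
Reagents that add atoms: 3-methylbutanoic anhydride, CC(C)CC(=O)OC(=O)CC(C)C
Why: DMAP-catalysed acylation of the secondary C8 hydroxyl, which is fast enough at 0 °C to outpace acetyl migration from O9 and leaves the tertiary C10 hydroxyl untouched.

Step 17
Reactants: 28 C8 isovalerate
Product: 29 iodoalkyne (full name in the list)
Conditions: N-iodosuccinimide, AgNO3 (10 mol %), acetone, rt, dark
Reagents that add atoms: N-iodosuccinimide, O=C1CCC(=O)N1I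
Why: Silver-catalysed iododesilylation of the alkynylsilane (via a silver acetylide) gives the 1-iodoalkyne directly under neutral conditions that tolerate the esters, lactone and free tertiary alcohol.

Step 18
Reactants: 29 iodoalkyne
Product: 30 C1,C10-diol (full name in the list)
Conditions: HF·pyridine, pyridine, THF, 0 °C → rt
Reagents that add atoms: none
Why: Buffered fluoride cleavage of the primary silyl ether, the only silyl group left in the molecule, under non-basic conditions that do not move the acyl groups.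

Step 19
Reactants: 30 C1,C10-diol
Product: 31 bis(triethylsilyl) ether (full name in the list)
Conditions: TESOTf (3 equiv), 2,6-lutidine, DCM, −78 → 0 °C
Reagents that add atoms: triethylsilyl trifluoromethanesulfonate, CC[Si](CC)(CC)OS(=O)(=O)C(F)(F)F
Why: Silyl triflate with a hindered base silylates both the primary and the tertiary hydroxyl, placing the C10 protecting group required in the cyclisation precursor.

Step 20
Reactants: 31 bis(triethylsilyl) ether
Product: 33 iodoalkyne aldehyde (cyclisation precursor; full name in the list), via primary alcohol 32 (not isolated)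
Conditions: (COCl)2, DMSO, DCM, −78 → −40 °C; then Et3N, −78 → 0 °C
Reagents that add atoms: none
Why: Swern oxidation applied directly to a primary triethylsilyl ether, which is cleaved by the chlorosulfonium salt far faster than the hindered tertiary one and oxidised in the same flask; C10 carries no hydrogen, so the aldehyde cannot epimerise.

Step 21
Reactants: 33 iodoalkyne aldehyde
Product: 35 ten-membered cyclic enyne carbinol (full name in the list), via alkynylchromium 34 (not isolated)
Conditions: CrCl2 (8 equiv), NiCl2 (0.4 equiv), degassed THF, rt, syringe-pump addition of 33 to a final 2 mM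
Reagents that add atoms: none
Why: Divalent chromium, helped by NiCl2 (insertion of zerovalent nickel into the C(sp)–I bond and transmetallation), converts the iodoalkyne into an alkynyl trivalent-chromium species that adds 1,2 to the chromium-bound C1 aldehyde. The closest known reaction type is the Nozaki–Hiyama–Kishi iodoalkyne–aldehyde macrocyclisation used for nine- and ten-membered cyclic enynes and enediynes. The ten-membered carbocycle closes in the 10-exo-trig mode (C2 onto the exocyclic C1=O), the Z-C4=C5 alkene holding both termini on one side and high dilution suppressing oligomers. The only new stereocentre, C1, is biased by the adjacent quaternary C10 but needs no control because it is oxidised in step 22. The step needs selectivity for the aldehyde over the lactone, two esters and the methylene lactone, which the non-basic, aldehyde-selective organochromium reagent provides, while the C10 silyl ether prevents α-ketol rearrangement and hemiacetal formation of the aldehyde.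

Step 22
Reactants: 35 cyclic enyne carbinol
Product: 36 cyclic ynone (full name in the list)
Conditions: Dess–Martin periodinane, NaHCO3, DCM, 0 °C
Reagents that add atoms: none
Why: Dess–Martin oxidation of the propargylic alcohol removes the C1 stereocentre and gives the strained C1-oxo C2≡C3 ynone under neutral conditions, with the C10 oxygen still silylated so that the ynone can be handled.

Step 23
Reactants: 36 cyclic ynone
Product: 38 target CNP0255553.1, via hydroxy ynone 37 (not isolated)
Conditions: HF·pyridine, THF, 0 °C → rt; AuCl3 (5 mol %), DCM, rt only if 37 persists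
Reagents that add atoms: none
Why: Desilylation frees the C10 hydroxyl, which adds transannularly to C3 of the bent, strain-activated ynone (5-endo-dig oxa-Michael addition, the known cyclisation of γ-hydroxy ynones to 3(2H)-furanones) to close the furanone ring; no stereocentre is formed or disturbed.

**Compound list**

1 | (S)-lactic acid | C[C@H](O)C(=O)O | starting material
2 | pivalaldehyde (2,2-dimethylpropanal) | CC(C)(C)C=O | starting material
3 | (2S,5S)-2-tert-butyl-5-methyl-1,3-dioxolan-4-one | C[C@@H]1O[C@H](C(C)(C)C)OC1=O | intermediate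
4 | acrolein (prop-2-enal) | C=CC=O | starting material
5 | lithium (2S)-2-tert-butyl-5-methyl-1,3-dioxol-4-olate (not isolated) | CC1=C([O-])O[C@@H](C(C)(C)C)O1.[Li+] | intermediate
6 | (2S,5R)-2-tert-butyl-5-[(1R)-1-hydroxyprop-2-en-1-yl]-5-methyl-1,3-dioxolan-4-one | C[C@]1([C@H](O)C=C)O[C@H](C(C)(C)C)OC1=O | intermediate
7 | (2S,3R)-2-methylpent-4-ene-1,2,3-triol | C=C[C@@H](O)[C@@](C)(O)CO | intermediate
8 | (2S,3R)-1-[(tert-butyldimethylsilyl)oxy]-2-methylpent-4-ene-2,3-diol | C=C[C@@H](O)[C@@](C)(O)CO[Si](C)(C)C(C)(C)C | intermediate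
9 | (3R,4S)-5-[(tert-butyldimethylsilyl)oxy]-4-hydroxy-4-methylpent-1-en-3-yl acetate | C=C[C@@H](OC(C)=O)[C@@](C)(O)CO[Si](C)(C)C(C)(C)C | intermediate
10 | secondary ozonide of 9: (1S,2S)-3-[(tert-butyldimethylsilyl)oxy]-2-hydroxy-2-methyl-1-(1,2,4-trioxolan-3-yl)propyl acetate, epimers at the trioxolane carbon (not isolated) | CC(=O)O[C@H](C1OCOO1)[C@@](C)(O)CO[Si](C)(C)C(C)(C)C | intermediate
11 | (2S,3S)-4-[(tert-butyldimethylsilyl)oxy]-3-hydroxy-3-methyl-1-oxobutan-2-yl acetate | O=C[C@@H](OC(C)=O)[C@@](C)(O)CO[Si](C)(C)C(C)(C)C | intermediate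
12 | (Z)-3-methylpent-2-en-4-yn-1-ol | C#C/C(C)=C\CO | starting material
13 | (Z)-trimethyl{[3-methyl-5-(trimethylsilyl)pent-2-en-4-yn-1-yl]oxy}silane (not isolated) | C[Si](C)(C)C#C/C(C)=C\CO[Si](C)(C)C | intermediate
14 | (Z)-3-methyl-5-(trimethylsilyl)pent-2-en-4-yn-1-ol | C[Si](C)(C)C#C/C(C)=C\CO | intermediate
15 | (Z)-3-methyl-5-(trimethylsilyl)pent-2-en-4-ynal | C[Si](C)(C)C#C/C(C)=C\C=O | intermediate
16 | methyl propiolate | C#CC(=O)OC | starting material
17 | methyl 3-(methylzincio)prop-2-ynoate (not isolated) | C[Zn]C#CC(=O)OC | intermediate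
18 | methyl (4R,5Z)-4-hydroxy-6-methyl-8-(trimethylsilyl)oct-5-ene-2,7-diynoate | C[Si](C)(C)C#C/C(C)=C\[C@@H](O)C#CC(=O)OC | intermediate
19 | methyl (2Z,4S,5Z)-4-hydroxy-6-methyl-8-(trimethylsilyl)octa-2,5-dien-7-ynoate (not isolated) | C[Si](C)(C)C#C/C(C)=C\[C@@H](O)/C=C\C(=O)OC | intermediate
20 | (5S)-5-[(1Z)-2-methyl-4-(trimethylsilyl)but-1-en-3-yn-1-yl]furan-2(5H)-one | C[Si](C)(C)C#C/C(C)=C\[C@H]1OC(=O)C=C1 | intermediate
21 | formaldehyde | C=O | starting material
22 | (5R)-3-(hydroxymethyl)-5-[(1Z)-2-methyl-4-(trimethylsilyl)but-1-en-3-yn-1-yl]furan-2(5H)-one | C[Si](C)(C)C#C/C(C)=C\[C@H]1OC(=O)C(CO)=C1 | intermediate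
23 | (5R)-3-(bromomethyl)-5-[(1Z)-2-methyl-4-(trimethylsilyl)but-1-en-3-yn-1-yl]furan-2(5H)-one | C[Si](C)(C)C#C/C(C)=C\[C@H]1OC(=O)C(CBr)=C1 | intermediate
24 | {[(5R)-5-[(1Z)-2-methyl-4-(trimethylsilyl)but-1-en-3-yn-1-yl]-2-oxo-2,5-dihydrofuran-3-yl]methyl}indium dibromide (not isolated) | C[Si](C)(C)C#C/C(C)=C\[C@H]1OC(=O)C(C[In](Br)Br)=C1 | intermediate
25 | (2R,3S)-4-[(tert-butyldimethylsilyl)oxy]-1,3-dihydroxy-3-methyl-1-{(2R,3R)-4-methylidene-2-[(1Z)-2-methyl-4-(trimethylsilyl)but-1-en-3-yn-1-yl]-5-oxooxolan-3-yl}butan-2-yl acetate, both epimers at C1 of the butyl chain (= C8) | C[Si](C)(C)C#C/C(C)=C\[C@H]1OC(=O)C(=C)[C@@H]1C(O)[C@@H](OC(C)=O)[C@@](C)(O)CO[Si](C)(C)C(C)(C)C | intermediate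
26 | (2S,3S)-4-[(tert-butyldimethylsilyl)oxy]-3-hydroxy-3-methyl-1-{(2R,3S)-4-methylidene-2-[(1Z)-2-methyl-4-(trimethylsilyl)but-1-en-3-yn-1-yl]-5-oxooxolan-3-yl}-1-oxobutan-2-yl acetate | C[Si](C)(C)C#C/C(C)=C\[C@H]1OC(=O)C(=C)[C@@H]1C(=O)[C@@H](OC(C)=O)[C@@](C)(O)CO[Si](C)(C)C(C)(C)C | intermediate
27 | (1S,2R,3S)-4-[(tert-butyldimethylsilyl)oxy]-1,3-dihydroxy-3-methyl-1-{(2R,3R)-4-methylidene-2-[(1Z)-2-methyl-4-(trimethylsilyl)but-1-en-3-yn-1-yl]-5-oxooxolan-3-yl}butan-2-yl acetate | C[Si](C)(C)C#C/C(C)=C\[C@H]1OC(=O)C(=C)[C@@H]1[C@H](O)[C@@H](OC(C)=O)[C@@](C)(O)CO[Si](C)(C)C(C)(C)C | intermediate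
28 | (1S,2R,3S)-2-(acetyloxy)-4-[(tert-butyldimethylsilyl)oxy]-3-hydroxy-3-methyl-1-{(2R,3S)-4-methylidene-2-[(1Z)-2-methyl-4-(trimethylsilyl)but-1-en-3-yn-1-yl]-5-oxooxolan-3-yl}butyl 3-methylbutanoate | C[Si](C)(C)C#C/C(C)=C\[C@H]1OC(=O)C(=C)[C@@H]1[C@H](OC(=O)CC(C)C)[C@@H](OC(C)=O)[C@@](C)(O)CO[Si](C)(C)C(C)(C)C | intermediate
29 | (1S,2R,3S)-2-(acetyloxy)-4-[(tert-butyldimethylsilyl)oxy]-3-hydroxy-1-{(2R,3S)-2-[(1Z)-4-iodo-2-methylbut-1-en-3-yn-1-yl]-4-methylidene-5-oxooxolan-3-yl}-3-methylbutyl 3-methylbutanoate | IC#C/C(C)=C\[C@H]1OC(=O)C(=C)[C@@H]1[C@H](OC(=O)CC(C)C)[C@@H](OC(C)=O)[C@@](C)(O)CO[Si](C)(C)C(C)(C)C | intermediate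
30 | (1S,2R,3S)-2-(acetyloxy)-3,4-dihydroxy-1-{(2R,3S)-2-[(1Z)-4-iodo-2-methylbut-1-en-3-yn-1-yl]-4-methylidene-5-oxooxolan-3-yl}-3-methylbutyl 3-methylbutanoate | IC#C/C(C)=C\[C@H]1OC(=O)C(=C)[C@@H]1[C@H](OC(=O)CC(C)C)[C@@H](OC(C)=O)[C@@](C)(O)CO | intermediate
31 | (1S,2R,3S)-2-(acetyloxy)-1-{(2R,3S)-2-[(1Z)-4-iodo-2-methylbut-1-en-3-yn-1-yl]-4-methylidene-5-oxooxolan-3-yl}-3-methyl-3,4-bis[(triethylsilyl)oxy]butyl 3-methylbutanoate | IC#C/C(C)=C\[C@H]1OC(=O)C(=C)[C@@H]1[C@H](OC(=O)CC(C)C)[C@@H](OC(C)=O)[C@@](C)(O[Si](CC)(CC)CC)CO[Si](CC)(CC)CC | intermediate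
32 | (1S,2R,3S)-2-(acetyloxy)-4-hydroxy-1-{(2R,3S)-2-[(1Z)-4-iodo-2-methylbut-1-en-3-yn-1-yl]-4-methylidene-5-oxooxolan-3-yl}-3-methyl-3-[(triethylsilyl)oxy]butyl 3-methylbutanoate (not isolated) | IC#C/C(C)=C\[C@H]1OC(=O)C(=C)[C@@H]1[C@H](OC(=O)CC(C)C)[C@@H](OC(C)=O)[C@@](C)(O[Si](CC)(CC)CC)CO | intermediate
33 | (1S,2R,3R)-2-(acetyloxy)-1-{(2R,3S)-2-[(1Z)-4-iodo-2-methylbut-1-en-3-yn-1-yl]-4-methylidene-5-oxooxolan-3-yl}-3-methyl-4-oxo-3-[(triethylsilyl)oxy]butyl 3-methylbutanoate (cyclisation precursor) | IC#C/C(C)=C\[C@H]1OC(=O)C(=C)[C@@H]1[C@H](OC(=O)CC(C)C)[C@@H](OC(C)=O)[C@@](C)(O[Si](CC)(CC)CC)C=O | intermediate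
34 | alkynylchromium dichloride of 33 (C2–CrCl2 in place of C2–I; not isolated) | Cl[Cr](Cl)C#C/C(C)=C\[C@H]1OC(=O)C(=C)[C@@H]1[C@H](OC(=O)CC(C)C)[C@@H](OC(C)=O)[C@@](C)(O[Si](CC)(CC)CC)C=O | intermediate
35 | (6R,7S,8S,9R,10S)-9-acetoxy-1-hydroxy-8-(3-methylbutanoyloxy)-10-(triethylsilyloxy)germacra-4Z,11(13)-dien-2-yn-12,6-olide (ten-membered cyclic enyne carbinol; either or both C1 epimers, drawn 1R) | O[C@@H]1C#C/C(C)=C\[C@H]2OC(=O)C(=C)[C@@H]2[C@H](OC(=O)CC(C)C)[C@@H](OC(C)=O)[C@@]1(C)O[Si](CC)(CC)CC | intermediate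
36 | (6R,7S,8S,9R,10R)-9-acetoxy-8-(3-methylbutanoyloxy)-1-oxo-10-(triethylsilyloxy)germacra-4Z,11(13)-dien-2-yn-12,6-olide | O=C1C#C/C(C)=C\[C@H]2OC(=O)C(=C)[C@@H]2[C@H](OC(=O)CC(C)C)[C@@H](OC(C)=O)[C@@]1(C)O[Si](CC)(CC)CC | intermediate
37 | (6R,7S,8S,9R,10R)-9-acetoxy-10-hydroxy-8-(3-methylbutanoyloxy)-1-oxogermacra-4Z,11(13)-dien-2-yn-12,6-olide (not isolated) | O=C1C#C/C(C)=C\[C@H]2OC(=O)C(=C)[C@@H]2[C@H](OC(=O)CC(C)C)[C@@H](OC(C)=O)[C@@]1(C)O | intermediate
38 | CNP0255553.1: (6R,7S,8S,9R,10R)-9-acetoxy-8-(3-methylbutanoyloxy)-1-oxo-3,10-epoxygermacra-2,4Z,11(13)-trien-12,6-olide | C=C1C(=O)O[C@@H]2/C=C(/C)C3=CC(=O)[C@](C)(O3)[C@H](OC(C)=O)[C@@H](OC(=O)CC(C)C)[C@@H]12 | target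

**Step count.** Total: 23 steps. Longest linear sequence: 17 steps (steps 1–6, then 13–23; the butenolide branch, steps 7–12, is equally long).

**Steps most likely to fail**

Step 21. Intermolecular coupling to oligomers and protonation of the alkynylchromium may outrun the strained ten-membered closure. The fallback forms the same C1–C2 bond from a terminal alkyne by amine/zinc acetylide addition, with no halide and no reducing metal. It sets out from 28: silver-catalysed protodesilylation (AgNO3 cat., acetone/H2O) would give the terminal alkyne F1; HF·pyridine would give the diol F2; TESOTf/2,6-lutidine would give the bis(triethylsilyl) ether F3; Swern oxidation would give the alkynyl aldehyde F4; slow addition of F4 to Zn(OTf)2 and Et3N in toluene at high dilution should close the ring and return to 35.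

Step 15. Exchange of the hindered tertiary C10 hydroxyl onto boron may be too slow, so that reduction becomes undirected with poor facial selectivity, while the sensitive ketone 26 epimerises at C9 or loses the C6 carboxylate by β-elimination. The fallback avoids the ketone altogether: it sets out from the 8R epimer of 25 (the one favoured in step 13) and inverts C8 while installing the ester by Mitsunobu esterification with 3-methylbutanoic acid (PPh3, DIAD, toluene, 0 °C), coming back at 28; no new compound is needed (F0).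

Step 11. Conjugate addition of the catalyst to the lactone may be slow, and competing γ-deprotonation would racemise C6 or degrade the butenolide. The fallback replaces the organocatalytic C–C bond formation by halogenation and cross-coupling: it sets out from 20, α-iodination (I2, pyridine, DCM) would give the 3-iodobutenolide F5, and Stille coupling with (tributylstannyl)methanol (Pd(PPh3)4, dioxane, 80 °C) comes back at 22.

**Further compounds**

F1 | step 21 | (1S,2R,3S)-2-(acetyloxy)-4-[(tert-butyldimethylsilyl)oxy]-3-hydroxy-3-methyl-1-{(2R,3S)-4-methylidene-2-[(1Z)-2-methylbut-1-en-3-yn-1-yl]-5-oxooxolan-3-yl}butyl 3-methylbutanoate | C#C/C(C)=C\[C@H]1OC(=O)C(=C)[C@@H]1[C@H](OC(=O)CC(C)C)[C@@H](OC(C)=O)[C@@](C)(O)CO[Si](C)(C)C(C)(C)C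
F2 | step 21 | (1S,2R,3S)-2-(acetyloxy)-3,4-dihydroxy-3-methyl-1-{(2R,3S)-4-methylidene-2-[(1Z)-2-methylbut-1-en-3-yn-1-yl]-5-oxooxolan-3-yl}butyl 3-methylbutanoate | C#C/C(C)=C\[C@H]1OC(=O)C(=C)[C@@H]1[C@H](OC(=O)CC(C)C)[C@@H](OC(C)=O)[C@@](C)(O)CO
F3 | step 21 | (1S,2R,3S)-2-(acetyloxy)-3-methyl-1-{(2R,3S)-4-methylidene-2-[(1Z)-2-methylbut-1-en-3-yn-1-yl]-5-oxooxolan-3-yl}-3,4-bis[(triethylsilyl)oxy]butyl 3-methylbutanoate | C#C/C(C)=C\[C@H]1OC(=O)C(=C)[C@@H]1[C@H](OC(=O)CC(C)C)[C@@H](OC(C)=O)[C@@](C)(O[Si](CC)(CC)CC)CO[Si](CC)(CC)CC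
F4 | step 21 | (1S,2R,3R)-2-(acetyloxy)-3-methyl-1-{(2R,3S)-4-methylidene-2-[(1Z)-2-methylbut-1-en-3-yn-1-yl]-5-oxooxolan-3-yl}-4-oxo-3-[(triethylsilyl)oxy]butyl 3-methylbutanoate | C#C/C(C)=C\[C@H]1OC(=O)C(=C)[C@@H]1[C@H](OC(=O)CC(C)C)[C@@H](OC(C)=O)[C@@](C)(O[Si](CC)(CC)CC)C=O
F0 | step 15 | none | none
F5 | step 11 | (5R)-3-iodo-5-[(1Z)-2-methyl-4-(trimethylsilyl)but-1-en-3-yn-1-yl]furan-2(5H)-one | C[Si](C)(C)C#C/C(C)=C\[C@H]1OC(=O)C(I)=C1
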